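How much D stands after 40 h when the charge of solid Z climbs from 0.20 M to 1.5 M?

| setting | elm | larch | midnight | summer | noon | dusk |
|---|---|---|---|---|---|---|
| Z | 0.17 M | 0.54 M | 0.20 M | 0.40 M | 0.80 M | 1.5 M |
| remark | run made earlier | run made earlier |  |  |  |  |
| time |  |  | 40 h | 40 h | 40 h | 40 h |

- elm (time / h: D / %, Z / %): 3.00: 0.4, 89.0; 8.00: 4.3, 74.3; 15.0: 9.1, 56.8; 40.0: 23.5, 1.2
- larch (time / h: D / %, Z / %): 5.00: 0, 94.5; 15.0: 5.0, 86.9; 25.0: 5.8, 78.2; 40.0: 7.0, 67.3

(scatter of a reading: 1 percentage point)

* [D] at the end for midnight, summer, noon, dusk, in this order
* the shape of the row from first to last (hardly changes / rises all the way / rises, then falls / falls all the way / falls, then rises)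

- Z is a solid; its amount is given per volume of the solution
- at the start none of Z is in solution
- "hardly changes" means that all values lie within two and a half points (for a concentration: within two and a half percent of the largest)

Larch, with solid to spare, lost 0.177 M of Z by 40.0 h, as read from its scattered readings. Call this the crossing charge c*, the amount of Z that a flask with solid to spare takes up in 40.0 h. Elm lost Z between 3.00 h and 15.0 h at 0.00456 M h⁻¹ and larch, averaged over its whole run, at 0.00441 M h⁻¹, which is close, so on these readings the loss of Z looks zero order in the charge.

Two extreme versions follow. The first treats the whole charge as dissolved, with [D] in proportion to it: elm's yield of 23.5% applied to dusk's charge gives 0.353 M, a figure for that version and not a forecast for dusk. The second treats the charge as far above c*, with the supply into solution independent of it, so [D] equals larch's 0.0378 M, a reading that carries a scatter of 1 percentage point. Elm, just below the crossing, gave 0.0400 M, close to that value. The smallest new charge, midnight's 0.20 M, lies above c*, though not far above it, so by this reading solid lasts to the end in each new flask, as in the second version. The reckoning here commits to about 0.0378 M in each flask, with Z left at 11.7% in midnight and 88.2% in dusk.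

The forecast agrees: 0.04 M, 0.04 M, 0.04 M, 0.04 M, a row that hardly changes, since the charges “still hold solid” at the end.

The flasks give 0.0394 M, 0.0394 M, 0.0394 M, 0.0394 M: the row hardly changes.

    G ⇌ D (K = 1.80, k = 0.00120 min⁻¹)
    G ⇌ L (K = 1.60, k = 0.00101 min⁻¹)
    D ⇌ X (K = 7.57, k = 4.57 × 10⁻⁴ min⁻¹)
    G ⇌ Q (K = 0.700, k = 4.47 × 10⁻⁴ min⁻¹)
    Z ⇌ G, rate k5*(cs5 - [G]) while solid is left; crystals form when [G] > cs5 (solubility = 0.110 M, k = 9.29 × 10⁻⁴ min⁻¹)

At 40.0 h, Z stood at 13.8% in midnight and 88.5% in dusk, so midnight had lost 0.172 M and dusk 0.172 M, against a c* of 0.177 M. While Z dissolved into G in midnight, the step between G and D had, by itself, a relaxation half-life of 6.19 h, shorter than the 22.3 h of the step between D and X, and at 40.0 h midnight still made D 1.70 times faster than it used D up, each step taken net.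

The earlier runs and the new flask were computed with constants of no real substance, noise included.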